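**Retrosynthetic overview**
1. The target is cut at C1–C2 (and C3–CH3) of its 3-methylalk-2-enyl ester unit into enyne 12, Me3Al and chloromethyl oleate 14. These are joined in one flask by syn-methylalumination of the terminal alkyne (C2≡C3), then palladium-catalysed alkenyl–CH2 coupling that brings in the complete oleate.
2. Enabling feature: C1 is an O-acylated CH2 on the trisubstituted (2E)-alkene C2=C3, whose C3 methyl is cis to C1. This is the imprint of syn Me–Al addition to a terminal alkyne followed by stereoretentive substitution at C2. The other alkenes (C6=C7, ring C2'=C3', the (Z)-alkene of the oleate) are tri- or 1,2-disubstituted and do not carbometalate.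
3. Enyne 12 comes from alkenyl iodide 8 and homopropargylzinc 10 (Negishi coupling, C5–C6). Iodide 8 comes from alkyne 6 by the same methylalumination, stopped with iodine, which sets the (6E)-alkene.
4. Alkyne 6 comes from iodide 5, alcohol 4 and ester 3. Ester 3 comes from (R)-allylic alcohol 2 by Johnson–Claisen 1,3-chirality transfer to C1', and 2 from enone 1 by CBS reduction, which sets the only stereocentre.
5. Ring order: the single cyclohexene ring is bought with 1 and no ring is formed in the route. Ester 14 is made from oleic acid 13 in one step.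

Key step: step 10

Remark on the chemistry: the ring stereocentre C1' is (S) (C2' > C6' > C9 > H). Chain positions are numbered C1–C9 from the ester-bearing CH2 of the C20 alcohol part, ring positions C1'–C6'. Compounds 1, 9 and 13 and all reagents are taken as purchasable.

**Step 1**
Reactants: 1 2,4,4-trimethylcyclohex-2-en-1-one
Product: 2 (1R)-2,4,4-trimethylcyclohex-2-en-1-ol
Conditions: (S)-2-methyl-CBS-oxazaborolidine (10 mol%), BH3·SMe2, THF, −20 °C; MeOH, then aq. NH4Cl
Reagents that add atoms: none
Why: Corey–Bakshi–Shibata reduction, in which the ketone binds the catalyst boron syn to its small CH2 flank (C6) and anti to the α-methylated alkene carbon C2, so that hydride reaches one carbonyl face and the (S)-catalyst should give the (R)-carbinol, the same sense as with aryl methyl ketones.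

**Step 2**
Reactants: 2 (1R)-2,4,4-trimethylcyclohex-2-en-1-ol
Product: 3 ethyl 2-[(1S)-2,6,6-trimethylcyclohex-2-en-1-yl]acetate
Conditions: MeC(OEt)3 (6 equiv), EtCO2H (cat.), 140 °C, EtOH distilled off
Reagents that add atoms: triethyl orthoacetate, CC(OCC)(OCC)OCC
Why: Johnson–Claisen rearrangement, whose ketene acetal, formed in situ on the C1 oxygen, must deliver its carbon suprafacially to C3 of the ring, so the (1R) C–O centre is relayed to the new (1S) C–C centre beside the gem-dimethyl carbon while the alkene moves to the position it holds in the target.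

**Step 3**
Reactants: 3 ethyl 2-[(1S)-2,6,6-trimethylcyclohex-2-en-1-yl]acetate
Product: 4 2-[(1S)-2,6,6-trimethylcyclohex-2-en-1-yl]ethan-1-ol
Conditions: LiAlH4, Et2O, 0 °C → rt; aq. NaOH work-up
Reagents that add atoms: none
Why: Hydride reduction of the ester to the primary alcohol, which leaves the trisubstituted alkene and the non-acidic allylic stereocentre untouched.

**Step 4**
Reactants: 4 2-[(1S)-2,6,6-trimethylcyclohex-2-en-1-yl]ethan-1-ol
Product: 5 (6S)-6-(2-iodoethyl)-1,5,5-trimethylcyclohex-1-ene
Conditions: PPh3, imidazole, I2, CH2Cl2, 0 °C → rt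
Reagents that add atoms: iodine, II
Why: Appel-type iodination, in which iodide displaces the oxyphosphonium group of the unhindered primary alcohol by SN2 under neutral conditions that do not touch the ring alkene.

**Step 5**
Reactants: 5 (6S)-6-(2-iodoethyl)-1,5,5-trimethylcyclohex-1-ene
Product: 6 (6S)-6-(but-3-yn-1-yl)-1,5,5-trimethylcyclohex-1-ene
Conditions: LiC≡CH·H2NCH2CH2NH2, DMSO, rt
Reagents that add atoms: lithium acetylide–ethylenediamine complex, [Li]C#C.NCCN
Why: SN2 alkylation of lithium acetylide by a primary iodide in DMSO, which adds the two alkyne carbons at a site three bonds away from the stereocentre.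

**Step 6**
Reactants: 6 (6S)-6-(but-3-yn-1-yl)-1,5,5-trimethylcyclohex-1-ene
Product: 8 (1E)-1-iodo-2-methyl-4-[(1S)-2,6,6-trimethylcyclohex-2-en-1-yl]but-1-ene, via alkenyldimethylalane 7 (not isolated)
Conditions: Me3Al (2 equiv), Cp2ZrCl2 (0.2 equiv), CH2Cl2, rt; then I2, THF, −30 → 0 °C; aq. Na2S2O3/NaHCO3
Reagents that add atoms: trimethylaluminium, C[Al](C)C; iodine, II
Why: Zirconium-catalysed methylalumination adds Me–Al syn to the terminal alkyne with methyl on the internal carbon, and iodinolysis of the C–Al bond with retention should give the (E)-iodide, the trisubstituted ring alkene being inert.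

**Step 7**
Reactants: 8 (1E)-1-iodo-2-methyl-4-[(1S)-2,6,6-trimethylcyclohex-2-en-1-yl]but-1-ene; 9 (4-bromobut-1-yn-1-yl)trimethylsilane
Product: 11 trimethyl{(5E)-6-methyl-8-[(1S)-2,6,6-trimethylcyclohex-2-en-1-yl]oct-5-en-1-yn-1-yl}silane, via alkylzinc bromide 10 (not isolated)
Conditions: 9, Zn dust, I2 (cat.), DMA, 80 °C; then 8, Pd(PPh3)4 (5 mol%), THF, rt → 40 °C
Reagents that add atoms: none
Why: Negishi coupling of a primary alkylzinc bromide, made by direct zinc insertion, with the alkenyl iodide, which forms the C5–C6 bond with retention of the (E) geometry and tolerates the silylalkyne.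

**Step 8**
Reactants: 11 trimethyl{(5E)-6-methyl-8-[(1S)-2,6,6-trimethylcyclohex-2-en-1-yl]oct-5-en-1-yn-1-yl}silane
Product: 12 (5E)-6-methyl-8-[(1S)-2,6,6-trimethylcyclohex-2-en-1-yl]oct-5-en-1-yne
Conditions: K2CO3 (0.2 equiv), MeOH, rt
Reagents that add atoms: none
Why: Carbonate-catalysed methanolysis cleaves the alkynyl C–Si bond selectively and frees the terminal alkyne needed for the key step.

**Step 9**
Reactants: 13 oleic acid [(9Z)-octadec-9-enoic acid]
Product: 14 chloromethyl (9Z)-octadec-9-enoate (chloromethyl oleate)
Conditions: ClCH2OSO2Cl, NaHCO3, Bu4NHSO4 (cat.), CH2Cl2/H2O, rt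
Reagents that add atoms: chloromethyl chlorosulfate, ClCOS(Cl)(=O)=O
Why: Phase-transfer O-alkylation of the carboxylate by chloromethyl chlorosulfate, in which chlorosulfate is displaced in preference to chloride so that the chloromethyl ester results under mild conditions that leave the (Z)-alkene unisomerised.

**Step 10**
Reactants: 12 (5E)-6-methyl-8-[(1S)-2,6,6-trimethylcyclohex-2-en-1-yl]oct-5-en-1-yne; 14 chloromethyl (9Z)-octadec-9-enoate
Product: 16 (2E,6E)-3,7-dimethyl-9-[(1S)-2,6,6-trimethylcyclohex-2-en-1-yl]nona-2,6-dien-1-yl (9Z)-octadec-9-enoate, via dienyldimethylalane 15 (not isolated)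
Conditions: 12, Me3Al (2 equiv), Cp2ZrCl2 (0.2 equiv), CH2Cl2, rt; volatiles and excess Me3Al removed in vacuo; THF; slow addition to 14 (1.3 equiv), Pd(PPh3)4 (5 mol%), THF, 0 °C → rt; aq. NaHCO3
Reagents that add atoms: trimethylaluminium, C[Al](C)C
Why: Proposed new method: Cp2ZrCl2 and Me3Al form a methylzirconocene cation that adds Me–Zr syn across the terminal alkyne of 12 with the methyl on the internal carbon C3, exchange with aluminium gives the (E)-alkenylalane 15, and zerovalent palladium then inserts into the activated C–Cl bond of 14, accepts the alkenyl group from aluminium and reductively eliminates to form the C2–C1 bond with retention of the alkene geometry. The closest known reaction types are the zirconium-catalysed methylalumination of terminal alkynes followed in the same flask by palladium- or nickel-catalysed coupling of the alkenylalane with benzylic and allylic chlorides, the direct alkylation of such alanes by chloromethyl methyl ether, and palladium couplings that pass through acyloxymethyl–palladium intermediates made from acyloxymethylzinc or acyloxymethyltrifluoroborate reagents; new is an acyloxymethyl chloride as the sp3 partner of an alkenylalane. No ring is closed and no stereocentre is formed; the (2E) geometry follows from syn addition and stereoretentive coupling, which place C1 cis to the C3 methyl. The step needs regioselective methyl delivery to C3, which the terminal alkyne secures, and chemoselectivity for the alkyne, which should hold because the C6=C7 and ring alkenes are trisubstituted and 14 with its (Z)-alkene is added only after the carbometalation. It also needs alkenyl rather than methyl transfer to palladium, and C–Cl insertion in preference to ionisation of the allylic C–O bond of the product or addition to the ester carbonyl; these should be secured by the faster transfer of sp2 carbon from aluminium, the absence of β-hydrogens on the CH2 unit, removal of excess Me3Al, the donor solvent THF, low temperature, and slow addition of 15 to an excess of 14.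

**Compound list**
1 | 2,4,4-trimethylcyclohex-2-en-1-one | CC1=CC(C)(C)CCC1=O | starting material
2 | (1R)-2,4,4-trimethylcyclohex-2-en-1-ol | O[C@H]1C(C)=CC(C)(C)CC1 | intermediate
3 | ethyl 2-[(1S)-2,6,6-trimethylcyclohex-2-en-1-yl]acetate | CCOC(=O)C[C@@H]1C(C)=CCCC1(C)C | intermediate
4 | 2-[(1S)-2,6,6-trimethylcyclohex-2-en-1-yl]ethan-1-ol | OCC[C@@H]1C(C)=CCCC1(C)C | intermediate
5 | (6S)-6-(2-iodoethyl)-1,5,5-trimethylcyclohex-1-ene | ICC[C@@H]1C(C)=CCCC1(C)C | intermediate
6 | (6S)-6-(but-3-yn-1-yl)-1,5,5-trimethylcyclohex-1-ene | C#CCC[C@@H]1C(C)=CCCC1(C)C | intermediate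
7 | dimethyl{(1E)-2-methyl-4-[(1S)-2,6,6-trimethylcyclohex-2-en-1-yl]but-1-en-1-yl}alane | C[Al](C)/C=C(\C)CC[C@@H]1C(C)=CCCC1(C)C | intermediate (not isolated)
8 | (1E)-1-iodo-2-methyl-4-[(1S)-2,6,6-trimethylcyclohex-2-en-1-yl]but-1-ene | I/C=C(\C)CC[C@@H]1C(C)=CCCC1(C)C | intermediate
9 | (4-bromobut-1-yn-1-yl)trimethylsilane | C[Si](C)(C)C#CCCBr | starting material
10 | [4-(trimethylsilyl)but-3-yn-1-yl]zinc bromide | C[Si](C)(C)C#CCC[Zn]Br | intermediate (not isolated)
11 | trimethyl{(5E)-6-methyl-8-[(1S)-2,6,6-trimethylcyclohex-2-en-1-yl]oct-5-en-1-yn-1-yl}silane | C[Si](C)(C)C#CCC/C=C(\C)CC[C@@H]1C(C)=CCCC1(C)C | intermediate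
12 | (5E)-6-methyl-8-[(1S)-2,6,6-trimethylcyclohex-2-en-1-yl]oct-5-en-1-yne | C#CCC/C=C(\C)CC[C@@H]1C(C)=CCCC1(C)C | intermediate
13 | oleic acid [(9Z)-octadec-9-enoic acid] | CCCCCCCC/C=C\CCCCCCCC(=O)O | starting material
14 | chloromethyl (9Z)-octadec-9-enoate | CCCCCCCC/C=C\CCCCCCCC(=O)OCCl | intermediate
15 | dimethyl{(1E,5E)-2,6-dimethyl-8-[(1S)-2,6,6-trimethylcyclohex-2-en-1-yl]octa-1,5-dien-1-yl}alane | C[Al](C)/C=C(\C)CC/C=C(\C)CC[C@@H]1C(C)=CCCC1(C)C | intermediate (not isolated)
16 | (2E,6E)-3,7-dimethyl-9-[(1S)-2,6,6-trimethylcyclohex-2-en-1-yl]nona-2,6-dien-1-yl (9Z)-octadec-9-enoate | CCCCCCCC/C=C\CCCCCCCC(=O)OC/C=C(\C)CC/C=C(\C)CC[C@@H]1C(C)=CCCC1(C)C | target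

**Step count**
Total steps: 10. Longest linear sequence: 9 steps (steps 1–8 and step 10); step 9 is a one-step side branch.

**Steps most likely to fail**

Step 10 (proposed new method). What may go wrong: transfer of methyl instead of the alkenyl group to palladium, Lewis-acid fragmentation of the chloromethyl ester before oxidative addition, or a second coupling at the allylic C–O bond of the product as it accumulates. The fallback sets out from 12 and comes back at 16, and uses only known chemistry. Enyne 12 is methylaluminated as in step 10 to 15 and the volatiles are removed. The alane is treated with n-BuLi (hexane/THF, −78 °C) to give lithium butyl{(1E,5E)-2,6-dimethyl-8-[(1S)-2,6,6-trimethylcyclohex-2-en-1-yl]octa-1,5-dien-1-yl}dimethylalanate F1. Paraformaldehyde then hydroxymethylates F1 at C2 with retention, which should give (2E,6E)-3,7-dimethyl-9-[(1S)-2,6,6-trimethylcyclohex-2-en-1-yl]nona-2,6-dien-1-ol F2. Steglich esterification of F2 with oleic acid 13 (EDC·HCl, DMAP, CH2Cl2, rt) should then give 16. The C1–C2 bond is still formed from the same alkenylalane, but the acyl group arrives in a separate operation.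

Step 2. What may go wrong: slow rearrangement at the crowded ring carbon next to the gem-dimethyl group, with acid-promoted dehydration of the allylic alcohol to a diene taking over. The fallback sets out from 2 and comes back at 4. An Eschenmoser–Claisen rearrangement of 2 with N,N-dimethylacetamide dimethyl acetal (xylene, 140 °C, no acid) should give N,N-dimethyl-2-[(1S)-2,6,6-trimethylcyclohex-2-en-1-yl]acetamide F3 with the same suprafacial chirality transfer. Reduction of F3 with LiH2NBH3 (THF, 0 °C → rt) should give alcohol 4 directly.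

Step 1. What may go wrong: insufficient enantiofacial discrimination in the hydride transfer, which would lower the enantiopurity of every later compound. The fallback sets out from 1 and comes back at 2. Luche reduction of 1 (NaBH4, CeCl3·7H2O, MeOH, 0 °C) should give racemic 2,4,4-trimethylcyclohex-2-en-1-ol F4. Lipase-catalysed acylation (Candida antarctica lipase B, vinyl acetate, hexane, rt) is expected, by the usual empirical preference of lipases for secondary alcohols, to convert the (R)-enantiomer into (1R)-2,4,4-trimethylcyclohex-2-en-1-yl acetate F5 and to leave (1S)-2,4,4-trimethylcyclohex-2-en-1-ol F6. After chromatographic separation, methanolysis of F5 (K2CO3, MeOH, rt) should give 2.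

**Further compounds**
F1 | step 10 | lithium butyl{(1E,5E)-2,6-dimethyl-8-[(1S)-2,6,6-trimethylcyclohex-2-en-1-yl]octa-1,5-dien-1-yl}dimethylalanate | [Li+].CCCC[Al-](C)(C)/C=C(\C)CC/C=C(\C)CC[C@@H]1C(C)=CCCC1(C)C
F2 | step 10 | (2E,6E)-3,7-dimethyl-9-[(1S)-2,6,6-trimethylcyclohex-2-en-1-yl]nona-2,6-dien-1-ol | OC/C=C(\C)CC/C=C(\C)CC[C@@H]1C(C)=CCCC1(C)C
F3 | step 2 | N,N-dimethyl-2-[(1S)-2,6,6-trimethylcyclohex-2-en-1-yl]acetamide | CN(C)C(=O)C[C@@H]1C(C)=CCCC1(C)C
F4 | step 1 | racemic 2,4,4-trimethylcyclohex-2-en-1-ol | OC1C(C)=CC(C)(C)CC1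
F5 | step 1 | (1R)-2,4,4-trimethylcyclohex-2-en-1-yl acetate | CC(=O)O[C@H]1C(C)=CC(C)(C)CC1
F6 | step 1 | (1S)-2,4,4-trimethylcyclohex-2-en-1-ol | O[C@@H]1C(C)=CC(C)(C)CC1
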